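**Strategy.** Both outer rings are cut back to cyclobutenones. Ring A (OCH3 para to its CH2 bridge) and ring C (OCH3 ortho to its bridge) each hold the triad C(OH)–C(CH3)–C(OCH3) inside a 1,3,5-trioxygenated arene (C2′–C3′–C4′ in ring A, C4″–C5″–C6″ in ring C). A twofold Danheiser benzannulation of a bis(3-benzyloxycyclobutenone) with 1-methoxyprop-1-yne builds both rings at once: the alkyne supplies the adjacent C–CH3 and C–OCH3 carbons, the ketene carbon becomes the phenolic C–OH. The precursor is the fully benzylated, butanoylated ring B carrying one cyclobutenone attached through its C4 (gives ring A) and one attached through its C2 (gives ring C).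

Key step: step 16

Remark (locants): ring B is the central ring (C1 butanoyl, C3 and C5 bridges). Ring A: C1′ bridge carbon, C2′ OH, C3′ CH3, C4′ OCH3, C5′ butanoyl, C6′ OH. Ring C: C1″ bridge carbon, C2″ OH, C3″ butanoyl, C4″ OH, C5″ CH3, C6″ OCH3.

Remark (stereochemistry): the target is achiral. The one stereocentre on the route, C4 of the C4-linked cyclobutenone (15, 29), is carried racemic and becomes aromatic in step 16.

Remark (precursor design): the three ring B oxygens stay benzylated from step 2 to the last step, so that no ring B phenol can trap a ketene and the diarylmethane links cannot exchange.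

Step 1
Reactants: 1 phloroglucinol; 2 butanoyl chloride
Product: 3 1-(2,4,6-trihydroxyphenyl)butan-1-one
Conditions: AlCl3, PhNO2, 65 °C; aq. HCl
Reagents that add atoms: none
Why: Friedel–Crafts C-acylation of the symmetrical triphenol should stop after one acyl group, because the chelated ketone deactivates the ring.

Step 2
Reactants: 3 1-(2,4,6-trihydroxyphenyl)butan-1-one
Product: 4 1-[2,4,6-tris(benzyloxy)phenyl]butan-1-one
Conditions: BnBr, K2CO3, DMF, 70 °C
Reagents that add atoms: benzyl bromide, BrCc1ccccc1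
Why: Williamson etherification of all three phenols in a dipolar aprotic solvent, where O-alkylation of the acylphloroglucinol anion should prevail over C-alkylation.

Step 3
Reactants: 4 1-[2,4,6-tris(benzyloxy)phenyl]butan-1-one
Product: 5 1-[2,4,6-tris(benzyloxy)-3-bromophenyl]butan-1-one
Conditions: NBS (1.0 equiv), MeCN, 0 °C
Reagents that add atoms: N-bromosuccinimide, O=C1CCC(=O)N1Br
Why: Electrophilic aromatic bromination at one of the two equivalent positions flanked by benzyloxy groups; the bromine slows a second substitution, so one equivalent should stop at the monobromide.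

Step 4
Reactants: 5 1-[2,4,6-tris(benzyloxy)-3-bromophenyl]butan-1-one; 6 (3-tert-butoxy-3-oxopropyl)zinc bromide
Product: 7 tert-butyl 3-[2,4,6-tris(benzyloxy)-3-butanoylphenyl]propanoate
Conditions: Pd(OAc)2, SPhos, THF, 50 °C
Reagents that add atoms: none
Why: Negishi coupling of the aryl bromide with a zinc homoenolate, which tolerates ketone and ester, with a bulky biarylphosphine to cope with the two ortho alkoxy groups.

Step 5
Reactants: 7 tert-butyl 3-[2,4,6-tris(benzyloxy)-3-butanoylphenyl]propanoate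
Product: 8 tert-butyl 3-[2,4,6-tris(benzyloxy)-3-bromo-5-butanoylphenyl]propanoate
Conditions: NBS, MeCN, 0 °C → rt
Reagents that add atoms: N-bromosuccinimide, O=C1CCC(=O)N1Br
Why: Electrophilic aromatic bromination of the only remaining ring hydrogen, still activated by two ortho and one para alkoxy group.

Step 6
Reactants: 8 tert-butyl 3-[2,4,6-tris(benzyloxy)-3-bromo-5-butanoylphenyl]propanoate; 9 (3-ethoxy-3-oxopropyl)zinc bromide
Product: 10 mixed tert-butyl/ethyl bis(propanoate) of ring B
Conditions: Pd(OAc)2, SPhos, THF, 60 °C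
Reagents that add atoms: none
Why: A second Negishi coupling delivers the ethyl ester arm, so that the two otherwise equivalent propanoate arms differ in their esters.

Step 7
Reactants: 10 mixed tert-butyl/ethyl bis(propanoate) of ring B
Product: 11 mono-acid mono-tert-butyl ester
Conditions: LiOH, THF/H2O, 0 °C → rt; 1 M HCl to pH 3
Reagents that add atoms: lithium hydroxide, [Li+].[OH-]
Why: Saponification by acyl–oxygen cleavage removes the ethyl ester only, since the tert-butyl ester is shielded from hydroxide.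

Step 8
Reactants: 11 mono-acid mono-tert-butyl ester; 12 ethoxyethyne
Product: 15 C4-linked 3-ethoxycyclobutenone tert-butyl ester (racemic), via acid chloride 13 (not isolated), via ketene 14 (not isolated)
Conditions: 1-chloro-N,N,2-trimethylprop-1-en-1-amine, CH2Cl2, 0 °C; then Et3N, ethoxyethyne (excess), Et2O, 0 °C → rt
Reagents that add atoms: none
Why: Dehydrochlorination gives an aldoketene that undergoes [2+2] cycloaddition with the ynol ether, the nucleophilic alkyne CH carbon bonding to the ketene carbonyl carbon, so the arm ends at C4 of a 3-ethoxycyclobutenone; the new stereocentre forms racemic and needs no control.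

Step 9
Reactants: 15 C4-linked 3-ethoxycyclobutenone tert-butyl ester
Product: 16 C2-linked 3-hydroxycyclobutenone tert-butyl ester
Conditions: 1 M HCl, THF, 0 °C → rt
Reagents that add atoms: water, O
Why: Acid hydrolysis of the vinylogous ester gives the 2-substituted cyclobutane-1,3-dione, which enolises towards the substituted carbon and so moves the arm to C2 of the enone; the tert-butyl ester should survive cold dilute acid.

Step 10
Reactants: 16 C2-linked 3-hydroxycyclobutenone tert-butyl ester; 17 benzyl alcohol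
Product: 18 C2-linked 3-benzyloxycyclobutenone tert-butyl ester
Conditions: BnOH, PPh3, DIAD, THF, 0 °C → rt
Reagents that add atoms: none
Why: Mitsunobu O-alkylation of the strongly acidic enol (a vinylogous carboxylic acid); the two oxygens of its anion are equivalent, so O-benzylation can give only the 2-substituted 3-benzyloxycyclobutenone.

Step 11
Reactants: 18 C2-linked 3-benzyloxycyclobutenone tert-butyl ester
Product: 19 C2-linked 3-benzyloxycyclobutenone propanoic acid
Conditions: TFA/CH2Cl2 (1:4), 0 °C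
Reagents that add atoms: none
Why: Acid-induced alkyl–oxygen cleavage of the tert-butyl ester under anhydrous conditions, which should spare the aryl benzyl ethers and, without water, the benzyl vinylogous ester.

Step 12
Reactants: 17 benzyl alcohol; 20 trichloroethene
Product: 23 benzyl (E)-1,2-dichlorovinyl ether, via potassium benzyl oxide 21 (not isolated), via dichloroethyne 22 (not isolated)
Conditions: KH, THF, 0 °C; Cl2C=CHCl, −50 °C → rt
Reagents that add atoms: none
Why: Base-induced elimination of HCl from trichloroethene followed by anti addition of the alkoxide to dichloroethyne gives the (E)-dichlorovinyl ether, the standard entry to ynol ethers.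

Step 13
Reactants: 23 benzyl (E)-1,2-dichlorovinyl ether
Product: 26 (benzyloxy)ethyne, via benzyl chloroethynyl ether 24 (not isolated), via lithium benzyloxyethynide 25 (not isolated)
Conditions: n-BuLi (2.2 equiv), THF, −78 °C; MeOH, −78 → 0 °C
Reagents that add atoms: none
Why: Vinylic deprotonation with loss of LiCl, chlorine–lithium exchange and cold protonation give the terminal ynol ether, to be kept as a cold solution and used at once because benzyl ynol ethers rearrange on warming.

Step 14
Reactants: 19 C2-linked 3-benzyloxycyclobutenone propanoic acid; 26 (benzyloxy)ethyne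
Product: 29 bis(cyclobutenone) precursor (racemic at the C4-linked ring), via acid chloride 27 (not isolated), via ketene 28 (not isolated)
Conditions: 1-chloro-N,N,2-trimethylprop-1-en-1-amine, CH2Cl2, 0 °C; then Et3N, (benzyloxy)ethyne (3 equiv), CH2Cl2, −20 °C → rt
Reagents that add atoms: none
Why: The same ketene–ynol ether [2+2] cycloaddition as in step 8, under neutral activation so that the first cyclobutenone survives, places the second arm at C4 of a 3-benzyloxycyclobutenone; its stereocentre forms racemic, which is of no consequence.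

Step 15
Reactants: 30 2-chloro-1,1-dimethoxyethane
Product: 32 1-methoxyprop-1-yne, via sodium methoxyethynide 31 (not isolated)
Conditions: NaNH2 (3 equiv), liq. NH3, −33 °C; MeI
Reagents that add atoms: iodomethane, CI
Why: Twofold base-induced elimination (methanol, then HCl) from the chloroacetal gives the sodium alkoxyacetylide, which is C-methylated in the same flask, the usual one-pot route to 1-alkoxyalk-1-ynes.

Step 16
Reactants: 29 bis(cyclobutenone) precursor; 32 1-methoxyprop-1-yne (two molecules are incorporated)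
Product: 37 three-ring bis(phenol), via bis(vinylketene) 33 (not isolated), via bis(vinylcyclobutenone) 34 (not isolated), via bis(dienylketene) 35 (not isolated), via bis(cyclohexadienone) 36 (not isolated)
Conditions: 1-methoxyprop-1-yne (6 equiv), toluene, 80 → 110 °C, sealed tube
Reagents that add atoms: none
Why: Heat opens each cyclobutenone by conrotatory four-electron ring opening to a vinylketene, the alkyne adds to the ketene C=C bond in a [2+2] cycloaddition (new bonds C2′–C3′ and C4′–C5′ in ring A, C4″–C5″ and C6″–C1″ in ring C), and the 4-vinylcyclobutenone so formed reopens to a dienylketene that cyclises and enolises to the phenol. The closest known reaction is the Danheiser benzannulation of cyclobutenones with alkoxyalkynes, applied here to two 3-alkoxycyclobutenones in one molecule. Ring A and ring C are each closed by a disrotatory six-electron electrocyclisation that joins the former ketene carbon (C2′ or C4″, the future C–OH) to the former cyclobutenone C4 (C1′ or C3″). No new stereocentre arises, and the racemic C4 centre of 29 ends as the aromatic carbon C1′. The step needs a single orientation of the alkyne, secured by the ynol ether polarisation that sends its nucleophilic, methyl-bearing carbon to the ketene carbonyl carbon; the para (ring A) or ortho (ring C) relation of OCH3 to the bridge then follows from the bridge sitting at cyclobutenone C4 or C2. An excess of the volatile alkyne in a closed vessel is meant to outrun ketene dimerisation and acylation of the new phenols.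

Step 17
Reactants: 37 three-ring bis(phenol)
Product: 38 heptabenzyl ether
Conditions: BnBr, K2CO3, DMF, 50 °C
Reagents that add atoms: benzyl bromide, BrCc1ccccc1
Why: Williamson etherification caps the two phenols made in step 16, so that the following acylation cannot be diverted to oxygen.

Step 18
Reactants: 38 heptabenzyl ether; 39 butanoic anhydride
Product: 41 heptabenzyl tris(butanoyl) compound, via butanoic trifluoroacetic anhydride 40 (not isolated)
Conditions: (PrCO)2O, (CF3CO)2O, CH2Cl2, 0 °C → rt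
Reagents that add atoms: none
Why: Anhydride exchange converts one molecule of 39 and one of trifluoroacetic anhydride into two molecules of the mixed anhydride 40, and each transfers one butanoyl group in a Friedel–Crafts acylation without a metal Lewis acid, so that 39 supplies both new acyl groups; each outer ring has one free position (C5′, C3″) flanked by two ether oxygens and para to a third, ring B has none, and benzyl ethers should tolerate the trifluoroacetic acid released at this temperature.

Step 19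
Reactants: 41 heptabenzyl tris(butanoyl) compound
Product: 42 target CNP0171986.0
Conditions: H2 (1 atm), Pd/C, EtOAc/MeOH, rt
Reagents that add atoms: none
Why: Hydrogenolysis of the seven benzyl ethers under neutral conditions should leave the hydrogen-bonded aryl ketones, the methyl ethers and the diarylmethane bridges untouched.

**Compound list**

1 | phloroglucinol | Oc1cc(O)cc(O)c1 | starting material
2 | butanoyl chloride | CCCC(=O)Cl | starting material
3 | 1-(2,4,6-trihydroxyphenyl)butan-1-one | CCCC(=O)c1c(O)cc(O)cc1O | intermediate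
4 | 1-[2,4,6-tris(benzyloxy)phenyl]butan-1-one | CCCC(=O)c1c(OCc2ccccc2)cc(OCc2ccccc2)cc1OCc1ccccc1 | intermediate
5 | 1-[2,4,6-tris(benzyloxy)-3-bromophenyl]butan-1-one | CCCC(=O)c1c(OCc2ccccc2)c(Br)c(OCc2ccccc2)cc1OCc1ccccc1 | intermediate
6 | (3-tert-butoxy-3-oxopropyl)zinc bromide | CC(C)(C)OC(=O)CC[Zn]Br | starting material
7 | tert-butyl 3-[2,4,6-tris(benzyloxy)-3-butanoylphenyl]propanoate | CCCC(=O)c1c(OCc2ccccc2)c(CCC(=O)OC(C)(C)C)c(OCc2ccccc2)cc1OCc1ccccc1 | intermediate
8 | tert-butyl 3-[2,4,6-tris(benzyloxy)-3-bromo-5-butanoylphenyl]propanoate | CCCC(=O)c1c(OCc2ccccc2)c(CCC(=O)OC(C)(C)C)c(OCc2ccccc2)c(Br)c1OCc1ccccc1 | intermediate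
9 | (3-ethoxy-3-oxopropyl)zinc bromide | CCOC(=O)CC[Zn]Br | starting material
10 | tert-butyl 3-[2,4,6-tris(benzyloxy)-3-butanoyl-5-(3-ethoxy-3-oxopropyl)phenyl]propanoate | CCCC(=O)c1c(OCc2ccccc2)c(CCC(=O)OC(C)(C)C)c(OCc2ccccc2)c(CCC(=O)OCC)c1OCc1ccccc1 | intermediate
11 | 3-[2,4,6-tris(benzyloxy)-3-butanoyl-5-(3-tert-butoxy-3-oxopropyl)phenyl]propanoic acid | CCCC(=O)c1c(OCc2ccccc2)c(CCC(=O)OC(C)(C)C)c(OCc2ccccc2)c(CCC(=O)O)c1OCc1ccccc1 | intermediate
12 | ethoxyethyne | CCOC#C | starting material
13 | 3-[2,4,6-tris(benzyloxy)-3-butanoyl-5-(3-tert-butoxy-3-oxopropyl)phenyl]propanoyl chloride | CCCC(=O)c1c(OCc2ccccc2)c(CCC(=O)OC(C)(C)C)c(OCc2ccccc2)c(CCC(=O)Cl)c1OCc1ccccc1 | intermediate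
14 | ketene from 13: tert-butyl 3-[2,4,6-tris(benzyloxy)-3-butanoyl-5-(3-oxoprop-2-en-1-yl)phenyl]propanoate | CCCC(=O)c1c(OCc2ccccc2)c(CCC(=O)OC(C)(C)C)c(OCc2ccccc2)c(CC=C=O)c1OCc1ccccc1 | intermediate
15 | tert-butyl 3-{2,4,6-tris(benzyloxy)-3-butanoyl-5-[(2-ethoxy-4-oxocyclobut-2-en-1-yl)methyl]phenyl}propanoate, racemic | CCCC(=O)c1c(OCc2ccccc2)c(CCC(=O)OC(C)(C)C)c(OCc2ccccc2)c(CC2C(=O)C=C2OCC)c1OCc1ccccc1 | intermediate
16 | tert-butyl 3-{2,4,6-tris(benzyloxy)-3-butanoyl-5-[(2-hydroxy-4-oxocyclobut-1-en-1-yl)methyl]phenyl}propanoate | CCCC(=O)c1c(OCc2ccccc2)c(CCC(=O)OC(C)(C)C)c(OCc2ccccc2)c(CC2=C(O)CC2=O)c1OCc1ccccc1 | intermediate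
17 | benzyl alcohol | OCc1ccccc1 | starting material
18 | tert-butyl 3-{2,4,6-tris(benzyloxy)-3-{[2-(benzyloxy)-4-oxocyclobut-1-en-1-yl]methyl}-5-butanoylphenyl}propanoate | CCCC(=O)c1c(OCc2ccccc2)c(CCC(=O)OC(C)(C)C)c(OCc2ccccc2)c(CC2=C(OCc3ccccc3)CC2=O)c1OCc1ccccc1 | intermediate
19 | 3-{2,4,6-tris(benzyloxy)-3-{[2-(benzyloxy)-4-oxocyclobut-1-en-1-yl]methyl}-5-butanoylphenyl}propanoic acid | CCCC(=O)c1c(OCc2ccccc2)c(CCC(=O)O)c(OCc2ccccc2)c(CC2=C(OCc3ccccc3)CC2=O)c1OCc1ccccc1 | intermediate
20 | trichloroethene | ClC=C(Cl)Cl | starting material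
21 | potassium benzyl oxide | [K+].[O-]Cc1ccccc1 | intermediate
22 | dichloroethyne | ClC#CCl | intermediate
23 | benzyl (E)-1,2-dichlorovinyl ether | Cl/C=C(/Cl)OCc1ccccc1 | intermediate
24 | benzyl chloroethynyl ether | ClC#COCc1ccccc1 | intermediate
25 | lithium (benzyloxy)ethynide | [Li]C#COCc1ccccc1 | intermediate
26 | (benzyloxy)ethyne | C#COCc1ccccc1 | intermediate
27 | acid chloride of 19 | CCCC(=O)c1c(OCc2ccccc2)c(CCC(=O)Cl)c(OCc2ccccc2)c(CC2=C(OCc3ccccc3)CC2=O)c1OCc1ccccc1 | intermediate
28 | ketene from 27 | CCCC(=O)c1c(OCc2ccccc2)c(CC=C=O)c(OCc2ccccc2)c(CC2=C(OCc3ccccc3)CC2=O)c1OCc1ccccc1 | intermediate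
29 | 1-{2,4,6-tris(benzyloxy)-3-{[2-(benzyloxy)-4-oxocyclobut-2-en-1-yl]methyl}-5-{[2-(benzyloxy)-4-oxocyclobut-1-en-1-yl]methyl}phenyl}butan-1-one, racemic at cyclobutenone C4 | CCCC(=O)c1c(OCc2ccccc2)c(CC2C(=O)C=C2OCc2ccccc2)c(OCc2ccccc2)c(CC2=C(OCc3ccccc3)CC2=O)c1OCc1ccccc1 | intermediate
30 | 2-chloro-1,1-dimethoxyethane | COC(CCl)OC | starting material
31 | sodium methoxyethynide | [Na+].[C-]#COC | intermediate
32 | 1-methoxyprop-1-yne | CC#COC | intermediate
33 | bis(vinylketene), both arms drawn at the same stage | CCCC(=O)c1c(OCc2ccccc2)c(C/C=C(\OCc2ccccc2)C=C=O)c(OCc2ccccc2)c(CC(=C=O)C(OCc2ccccc2)=C)c1OCc1ccccc1 | intermediate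
34 | bis(4-vinyl-3-methoxy-2-methylcyclobutenone), mixture of stereoisomers | CCCC(=O)c1c(OCc2ccccc2)c(C/C=C(\OCc2ccccc2)C2C(=O)C(C)=C2OC)c(OCc2ccccc2)c(CC2(C(OCc3ccccc3)=C)C(=O)C(C)=C2OC)c1OCc1ccccc1 | intermediate
35 | bis(dienylketene), geometry that can cyclise | CCCC(=O)c1c(OCc2ccccc2)c(C/C=C(\OCc2ccccc2)/C=C(OC)\C(C)=C=O)c(OCc2ccccc2)c(C/C(C(OCc2ccccc2)=C)=C(\OC)C(C)=C=O)c1OCc1ccccc1 | intermediate
36 | bis(cyclohexa-2,4-dienone), racemic at the ring A sp3 carbon | CCCC(=O)c1c(OCc2ccccc2)c(CC2C(=O)C(C)=C(OC)C=C2OCc2ccccc2)c(OCc2ccccc2)c(CC2=C(OCc3ccccc3)CC(=O)C(C)=C2OC)c1OCc1ccccc1 | intermediate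
37 | 1-{2,4,6-tris(benzyloxy)-3-[(6-benzyloxy-2-hydroxy-4-methoxy-3-methylphenyl)methyl]-5-[(2-benzyloxy-4-hydroxy-6-methoxy-5-methylphenyl)methyl]phenyl}butan-1-one | CCCC(=O)c1c(OCc2ccccc2)c(Cc2c(O)c(C)c(OC)cc2OCc2ccccc2)c(OCc2ccccc2)c(Cc2c(OCc3ccccc3)cc(O)c(C)c2OC)c1OCc1ccccc1 | intermediate
38 | 1-{2,4,6-tris(benzyloxy)-3-[(2,6-bis(benzyloxy)-4-methoxy-3-methylphenyl)methyl]-5-[(2,4-bis(benzyloxy)-6-methoxy-5-methylphenyl)methyl]phenyl}butan-1-one | CCCC(=O)c1c(OCc2ccccc2)c(Cc2c(OCc3ccccc3)c(C)c(OC)cc2OCc2ccccc2)c(OCc2ccccc2)c(Cc2c(OCc3ccccc3)cc(OCc3ccccc3)c(C)c2OC)c1OCc1ccccc1 | intermediate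
39 | butanoic anhydride | CCCC(=O)OC(=O)CCC | starting material
40 | butanoic trifluoroacetic anhydride | CCCC(=O)OC(=O)C(F)(F)F | intermediate
41 | 1-{2,4,6-tris(benzyloxy)-3-[(2,6-bis(benzyloxy)-3-butanoyl-4-methoxy-5-methylphenyl)methyl]-5-[(2,4-bis(benzyloxy)-3-butanoyl-6-methoxy-5-methylphenyl)methyl]phenyl}butan-1-one | CCCC(=O)c1c(OCc2ccccc2)c(Cc2c(OCc3ccccc3)c(C)c(OC)c(C(=O)CCC)c2OCc2ccccc2)c(OCc2ccccc2)c(Cc2c(OCc3ccccc3)c(C(=O)CCC)c(OCc3ccccc3)c(C)c2OC)c1OCc1ccccc1 | intermediate
42 | 1-{3-[(3-butanoyl-2,6-dihydroxy-4-methoxy-5-methylphenyl)methyl]-5-[(3-butanoyl-2,4-dihydroxy-6-methoxy-5-methylphenyl)methyl]-2,4,6-trihydroxyphenyl}butan-1-one (CNP0171986.0) | CCCC(=O)c1c(O)c(Cc2c(O)c(C)c(OC)c(C(=O)CCC)c2O)c(O)c(Cc2c(O)c(C(=O)CCC)c(O)c(C)c2OC)c1O | target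

**Count and risk**

Total steps: 19 (16 on the main line, 3 in side branches: steps 12, 13 and 15). Longest linear sequence: 16 steps (1–11, 14, 16–19).

Steps most likely to fail:

1. Step 16. A vinylketene on one arm may be trapped by the phenol already formed on the other arm (ester formation within or between molecules), the ketenes may dimerise, or only one of the two cyclobutenones may be consumed. The fallback closes one ring at a time with the same known reactions and sets out from 18. Heating 18 with 32 (toluene, 110 °C, sealed tube) should close ring C alone and give the ring C phenol tert-butyl ester F1. Benzylation (BnBr, K2CO3, DMF) gives the benzyl ether F2, and TFA/CH2Cl2 frees the propanoic acid F3. Activation with 1-chloro-N,N,2-trimethylprop-1-en-1-amine gives the acid chloride F4, Et3N gives the ketene F5, and cycloaddition with 26 gives the C4-linked mono(cyclobutenone) F6. Heating with 32 then closes ring A to the ring A phenol F7, in a molecule that no longer holds a free phenol when the ketene is formed. Benzylation of F7 (BnBr, K2CO3, DMF) comes back to the route at 38.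

2. Step 18. Substitution at the two crowded positions may be slow, and on forcing the acid medium may begin to cleave benzyl ethers or protonate the electron-rich rings at the bridge carbons. The fallback changes electrophile and substrate and sets out from 37, leaving step 17 out. A Houben–Hoesch acylation of the free bis(phenol) with butanenitrile (ZnCl2, HCl gas, Et2O, 0 °C), C-selective on rings that carry a free hydroxyl para (ring A) or ortho (ring C) to the open position, should give the bis(ketiminium chloride) F8. Hydrolysis (H2O, 60 °C) gives the pentabenzyl tris(butanoyl) bis(phenol) F9. Hydrogenolysis of its five benzyl ethers (H2, Pd/C, EtOAc/MeOH) comes back to the route at 42.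

3. Step 10. The ambident enolate of the cyclobutanedione may be benzylated on carbon, or the strained ring may be opened by the alcohol. The fallback replaces alkylation by addition–elimination and sets out from 16. Oxalyl chloride with catalytic DMF (CH2Cl2, 0 °C) should convert the vinylogous acid into the 3-chlorocyclobutenone F10. Substitution of the vinylogous acid chloride by 17 with Et3N (CH2Cl2, 0 °C), which can only form the C–O bond, comes back to the route at 18.

**Further compounds**

F1 | step 16 | ring C phenol tert-butyl ester | CCCC(=O)c1c(OCc2ccccc2)c(CCC(=O)OC(C)(C)C)c(OCc2ccccc2)c(Cc2c(OCc3ccccc3)cc(O)c(C)c2OC)c1OCc1ccccc1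
F2 | step 16 | benzyl ether of F1 | CCCC(=O)c1c(OCc2ccccc2)c(CCC(=O)OC(C)(C)C)c(OCc2ccccc2)c(Cc2c(OCc3ccccc3)cc(OCc3ccccc3)c(C)c2OC)c1OCc1ccccc1
F3 | step 16 | propanoic acid from F2 | CCCC(=O)c1c(OCc2ccccc2)c(CCC(=O)O)c(OCc2ccccc2)c(Cc2c(OCc3ccccc3)cc(OCc3ccccc3)c(C)c2OC)c1OCc1ccccc1
F4 | step 16 | acid chloride of F3 | CCCC(=O)c1c(OCc2ccccc2)c(CCC(=O)Cl)c(OCc2ccccc2)c(Cc2c(OCc3ccccc3)cc(OCc3ccccc3)c(C)c2OC)c1OCc1ccccc1
F5 | step 16 | ketene from F4 | CCCC(=O)c1c(OCc2ccccc2)c(CC=C=O)c(OCc2ccccc2)c(Cc2c(OCc3ccccc3)cc(OCc3ccccc3)c(C)c2OC)c1OCc1ccccc1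
F6 | step 16 | C4-linked mono(cyclobutenone) with ring C closed, racemic | CCCC(=O)c1c(OCc2ccccc2)c(CC2C(=O)C=C2OCc2ccccc2)c(OCc2ccccc2)c(Cc2c(OCc3ccccc3)cc(OCc3ccccc3)c(C)c2OC)c1OCc1ccccc1
F7 | step 16 | ring A phenol with ring C benzylated | CCCC(=O)c1c(OCc2ccccc2)c(Cc2c(O)c(C)c(OC)cc2OCc2ccccc2)c(OCc2ccccc2)c(Cc2c(OCc3ccccc3)cc(OCc3ccccc3)c(C)c2OC)c1OCc1ccccc1
F8 | step 18 | bis(ketiminium chloride) | CCCC(=O)c1c(OCc2ccccc2)c(Cc2c(O)c(C)c(OC)c(C(=[NH2+])CCC)c2OCc2ccccc2)c(OCc2ccccc2)c(Cc2c(OCc3ccccc3)c(C(=[NH2+])CCC)c(O)c(C)c2OC)c1OCc1ccccc1.[Cl-].[Cl-]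
F9 | step 18 | pentabenzyl tris(butanoyl) bis(phenol) | CCCC(=O)c1c(OCc2ccccc2)c(Cc2c(O)c(C)c(OC)c(C(=O)CCC)c2OCc2ccccc2)c(OCc2ccccc2)c(Cc2c(OCc3ccccc3)c(C(=O)CCC)c(O)c(C)c2OC)c1OCc1ccccc1
F10 | step 10 | C2-linked 3-chlorocyclobutenone tert-butyl ester | CCCC(=O)c1c(OCc2ccccc2)c(CCC(=O)OC(C)(C)C)c(OCc2ccccc2)c(CC2=C(Cl)CC2=O)c1OCc1ccccc1
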